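**Retrosynthetic overview**

1. The target is (2S,4R)-4′,7-dihydroxyflavan-(4→8)-(−)-epiafzelechin. The last skeletal bond, C4(upper)–C8(lower), is made by Friedel–Crafts capture of the upper flavan-4-yl cation by 5,7,4′-tri-O-benzyl-epiafzelechin, anti to the 2-aryl group.
2. The upper pyran ring (O1–C2–C3–C4–C4a–C8a) is not closed as a six-membered ring. It comes from a seven-membered 2-aryl-2,3,4,5-tetrahydro-1,4-benzoxazepine whose N4 sits between C3 and the benzylic C5; deleting that nitrogen joins the two carbons as C3–C4.
3. Enabling feature: C4 of the upper unit is a benzylic CH2 of the resorcinol ring A (para to the 7-oxygen, ortho to O1), so its C–N bond breaks homolytically with loss of N2. The C2 stereocentre (aryl, O1) is β to nitrogen and is not touched. The same benzylic C4–H is later removed by DDQ.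
4. Ring order: C2 stereocentre by asymmetric transfer hydrogenation → oxazepine ring by Cu-catalysed aryl ether formation → contraction to upper ring C → C4 activation → interflavan bond → global debenzylation. Rings A and B and the whole lower unit are bought.

Key step: step 5

Assumption: (−)-epiafzelechin [(2R,3R)] is bought as the natural flavan-3-ol and used as the intact lower unit; compound 15 is carried on as its C4 epimer mixture because both epimers ionise to the same benzylic cation.

**Route**

Step 1
Reactants: 1 2-bromo-1-[4-(benzyloxy)phenyl]ethan-1-one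
Product: 2 2-azido-1-[4-(benzyloxy)phenyl]ethan-1-one
Conditions: NaN3, acetone/H2O, 0 °C → rt
Reagents that add atoms: sodium azide, [Na+].[N-]=[N+]=[N-]
Why: SN2 displacement of the activated phenacyl bromide by azide (azidation) should be fast and clean, and no stereocentre is involved.

Step 2
Reactants: 2 2-azido-1-[4-(benzyloxy)phenyl]ethan-1-one
Product: 3 (1R)-2-azido-1-[4-(benzyloxy)phenyl]ethan-1-ol
Conditions: RuCl[(S,S)-TsDPEN](p-cymene) (1 mol%), HCO2H/Et3N (5:2), DMF, rt
Reagents that add atoms: none
Why: Noyori asymmetric transfer hydrogenation of an α-azido aryl ketone, in which the (S,S)-ligand delivers hydride through the aryl CH–π-organised six-membered transition state to the face that gives the (R)-carbinol (the future C2), while azide and benzyl ether are inert to the ruthenium hydride.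

Step 3
Reactants: 3 (1R)-2-azido-1-[4-(benzyloxy)phenyl]ethan-1-ol; 4 4-(benzyloxy)-2-bromobenzaldehyde
Product: 8 (1R)-2-({[4-(benzyloxy)-2-bromophenyl]methyl}amino)-1-[4-(benzyloxy)phenyl]ethan-1-ol, via iminophosphorane 5 (not isolated), via primary amine 6 (not isolated), via imine 7 (not isolated)
Conditions: PPh3, THF/H2O, 50 °C; then 4, MeOH, rt; NaBH4, 0 °C
Reagents that add atoms: none
Why: Staudinger reduction (water hydrolyses the iminophosphorane before it can close to an aziridine) followed by reductive amination with the aldehyde should give the secondary amine in one pot, leaving the carbinol stereocentre, the aryl bromide and the benzyl ethers untouched.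

Step 4
Reactants: 8 (1R)-2-({[4-(benzyloxy)-2-bromophenyl]methyl}amino)-1-[4-(benzyloxy)phenyl]ethan-1-ol
Product: 9 (2R)-8-(benzyloxy)-2-[4-(benzyloxy)phenyl]-2,3,4,5-tetrahydro-1,4-benzoxazepine
Conditions: CuI (10 mol%), 3,4,7,8-tetramethyl-1,10-phenanthroline (20 mol%), Cs2CO3, toluene, 110 °C
Reagents that add atoms: none
Why: Ullmann-type intramolecular C–O coupling, O-selective for amino alcohols with this phenanthroline ligand and Cs2CO3, should close the seven-membered ring at the aryl carbon, so the carbinol C–O bond is never broken and C2 is retained.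

Step 5
Reactants: 9 (2R)-8-(benzyloxy)-2-[4-(benzyloxy)phenyl]-2,3,4,5-tetrahydro-1,4-benzoxazepine
Product: 13 (2S)-7-(benzyloxy)-2-[4-(benzyloxy)phenyl]-3,4-dihydro-2H-chromene [(2S)-4′,7-di-O-benzylflavan], via N-amino amide adduct 10 (not isolated), via isodiazene 11 (not isolated), via diradical 12 (not isolated)
Conditions: N-(benzyloxy)-N-(pivaloyloxy)-4-(trifluoromethyl)benzamide (1.5 equiv), THF, 45 °C
Reagents that add atoms: none
Why: The secondary amine of 9 attacks the anomeric amide at nitrogen with loss of pivalate to give 10, which expels benzyl 4-(trifluoromethyl)benzoate by reductive elimination to give isodiazene 11; 11 loses N2 by homolysis of the N–C5 bond (benzylic to ring A, para to the 7-benzyloxy group) and then of N–C3, and the tethered singlet diradical 12 collapses to the C3–C4 bond. The closest known reaction type is the nitrogen deletion of benzylic secondary amines through isodiazenes (anomeric-amide reagent, or classically oxidation of 1,1-disubstituted hydrazines), which contracts cyclic amines by one ring atom. The six-membered pyran ring is closed by intramolecular radical–radical recombination of C3 with C4, the two carbons that were geminal on nitrogen, so it is a ring contraction by extrusion and not a polar cyclisation. No new stereocentre is formed: C2, set in step 2, is β to the C3 radical, is never ionised or planarised, and is carried through with retention, the descriptor changing from R to S only because the CIP priorities change when nitrogen leaves. The step needs recombination to outrun β-scission of the O1–C2 bond and intramolecular disproportionation; the short tether, the benzylic stabilisation at C4 and the absence of any other N–H or O–H group in 9 should secure this.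

Step 6
Reactants: 13 (2S)-7-(benzyloxy)-2-[4-(benzyloxy)phenyl]-3,4-dihydro-2H-chromene
Product: 15 (2S,4R)-7-(benzyloxy)-2-[4-(benzyloxy)phenyl]-4-(2-ethoxyethoxy)-3,4-dihydro-2H-chromene (2,4-trans epimer drawn; C4 epimer carried along), via flavan-4-yl cation 14 (not isolated)
Conditions: DDQ, 2-ethoxyethanol, CH2Cl2, 0 °C → rt
Reagents that add atoms: 2-ethoxyethanol, CCOCCO
Why: DDQ oxidative benzylic etherification, in which hydride should be abstracted from C4–H (the only benzylic C–H of the more electron-rich resorcinol-type ring A, para to the 7-benzyloxy group and ortho to O1) to give cation 14 that the alcohol traps mainly anti to the 2-aryl group, the C4 configuration being irrelevant for the next step.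

Step 7
Reactants: 16 (−)-epiafzelechin [(2R,3R)-2-(4-hydroxyphenyl)chromane-3,5,7-triol]
Product: 17 5,7,4′-tri-O-benzyl-(−)-epiafzelechin [(2R,3R)-5,7-bis(benzyloxy)-2-[4-(benzyloxy)phenyl]chroman-3-ol]
Conditions: BnBr, K2CO3, DMF, 0 °C → rt
Reagents that add atoms: benzyl bromide, BrCc1ccccc1
Why: Williamson etherification in which the three phenols are alkylated selectively over the secondary 3-hydroxyl with carbonate base, the low temperature limiting base-induced epimerisation at C2.

Step 8
Reactants: 15 (2S,4R)-7-(benzyloxy)-2-[4-(benzyloxy)phenyl]-4-(2-ethoxyethoxy)-3,4-dihydro-2H-chromene; 17 5,7,4′-tri-O-benzyl-(−)-epiafzelechin (excess)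
Product: 18 (2S,4R)-4′,7-di-O-benzylflavan-(4→8)-5,7,4′-tri-O-benzyl-(−)-epiafzelechin [(2R,3R)-5,7-bis(benzyloxy)-8-{(2S,4R)-7-(benzyloxy)-2-[4-(benzyloxy)phenyl]chroman-4-yl}-2-[4-(benzyloxy)phenyl]chroman-3-ol]
Conditions: TMSOTf (cat.), CH2Cl2, −78 → −40 °C; then Et3N
Reagents that add atoms: none
Why: TMSOTf ionises the 4-(2-ethoxyethoxy) group of either C4 epimer of 15 to the same benzylic flavan-4-yl cation that step 6 passes through (compound 14), and Friedel–Crafts alkylation by C8 of the phloroglucinol-type ring of 17 (the usual site for benzylated flavan-3-ols, used in excess to suppress oligomers) should occur by axial attack anti to the pseudo-equatorial 2-aryl group to give the 2,4-trans (4R) interflavan bond.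

Step 9
Reactants: 18 (2S,4R)-4′,7-di-O-benzylflavan-(4→8)-5,7,4′-tri-O-benzyl-(−)-epiafzelechin
Product: 19 (2R,3R)-8-[(2S,4R)-7-hydroxy-2-(4-hydroxyphenyl)chroman-4-yl]-2-(4-hydroxyphenyl)chromane-3,5,7-triol (target)
Conditions: H2 (1 atm), Pd(OH)2/C, THF/MeOH/H2O, rt
Reagents that add atoms: none
Why: Catalytic hydrogenolysis of the five benzyl ethers under neutral conditions should leave the flavan C2–O1 bonds, the interflavan bond and all four stereocentres untouched, as is usual in proanthocyanidin deprotection.

**Compound list**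

1 | 2-bromo-1-[4-(benzyloxy)phenyl]ethan-1-one | O=C(CBr)c1ccc(OCc2ccccc2)cc1 | starting material
2 | 2-azido-1-[4-(benzyloxy)phenyl]ethan-1-one | [N-]=[N+]=NCC(=O)c1ccc(OCc2ccccc2)cc1 | intermediate
3 | (1R)-2-azido-1-[4-(benzyloxy)phenyl]ethan-1-ol | [N-]=[N+]=NC[C@H](O)c1ccc(OCc2ccccc2)cc1 | intermediate
4 | 4-(benzyloxy)-2-bromobenzaldehyde | O=Cc1ccc(OCc2ccccc2)cc1Br | starting material
5 | (1R)-1-[4-(benzyloxy)phenyl]-2-[(triphenyl-λ5-phosphanylidene)amino]ethan-1-ol (iminophosphorane) | O[C@@H](CN=P(c1ccccc1)(c1ccccc1)c1ccccc1)c1ccc(OCc2ccccc2)cc1 | intermediate (not isolated)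
6 | (1R)-2-amino-1-[4-(benzyloxy)phenyl]ethan-1-ol | NC[C@H](O)c1ccc(OCc2ccccc2)cc1 | intermediate (not isolated)
7 | (1R)-2-{(E)-[4-(benzyloxy)-2-bromobenzylidene]amino}-1-[4-(benzyloxy)phenyl]ethan-1-ol (imine) | O[C@@H](C/N=C/c1ccc(OCc2ccccc2)cc1Br)c1ccc(OCc2ccccc2)cc1 | intermediate (not isolated)
8 | (1R)-2-({[4-(benzyloxy)-2-bromophenyl]methyl}amino)-1-[4-(benzyloxy)phenyl]ethan-1-ol | O[C@@H](CNCc1ccc(OCc2ccccc2)cc1Br)c1ccc(OCc2ccccc2)cc1 | intermediate
9 | (2R)-8-(benzyloxy)-2-[4-(benzyloxy)phenyl]-2,3,4,5-tetrahydro-1,4-benzoxazepine | O1[C@@H](CNCc2ccc(OCc3ccccc3)cc21)c1ccc(OCc3ccccc3)cc1 | intermediate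
10 | N-(benzyloxy)-N-{(2R)-8-(benzyloxy)-2-[4-(benzyloxy)phenyl]-2,3-dihydro-1,4-benzoxazepin-4(5H)-yl}-4-(trifluoromethyl)benzamide | O1[C@@H](CN(N(OCc3ccccc3)C(=O)c3ccc(C(F)(F)F)cc3)Cc2ccc(OCc3ccccc3)cc21)c1ccc(OCc3ccccc3)cc1 | intermediate (not isolated)
11 | isodiazene (1,1-diazene) of 9, N4=N | O1[C@@H](C[N+](=[N-])Cc2ccc(OCc3ccccc3)cc21)c1ccc(OCc3ccccc3)cc1 | intermediate (not isolated)
12 | C3/C4 diradical left after loss of N2 from 11 | [CH2][C@H](Oc1cc(OCc2ccccc2)ccc1[CH2])c1ccc(OCc2ccccc2)cc1 | intermediate (not isolated)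
13 | (2S)-7-(benzyloxy)-2-[4-(benzyloxy)phenyl]-3,4-dihydro-2H-chromene | O1[C@@H](CCc2ccc(OCc3ccccc3)cc21)c1ccc(OCc3ccccc3)cc1 | intermediate
14 | (2S)-7-(benzyloxy)-2-[4-(benzyloxy)phenyl]chroman-4-ylium (flavan-4-yl cation) | O1[C@@H](C[CH+]c2ccc(OCc3ccccc3)cc21)c1ccc(OCc3ccccc3)cc1 | intermediate (not isolated)
15 | (2S,4R)-7-(benzyloxy)-2-[4-(benzyloxy)phenyl]-4-(2-ethoxyethoxy)-3,4-dihydro-2H-chromene (2,4-trans epimer; C4 epimer carried along) | O1[C@@H](C[C@@H](OCCOCC)c2ccc(OCc3ccccc3)cc21)c1ccc(OCc3ccccc3)cc1 | intermediate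
16 | (−)-epiafzelechin, (2R,3R)-2-(4-hydroxyphenyl)chromane-3,5,7-triol | Oc1cc(O)c2c(c1)O[C@H](c1ccc(O)cc1)[C@H](O)C2 | starting material
17 | (2R,3R)-5,7-bis(benzyloxy)-2-[4-(benzyloxy)phenyl]chroman-3-ol | c1ccccc1COc1cc(OCc3ccccc3)c2c(c1)O[C@H](c1ccc(OCc3ccccc3)cc1)[C@H](O)C2 | intermediate
18 | (2R,3R)-5,7-bis(benzyloxy)-8-{(2S,4R)-7-(benzyloxy)-2-[4-(benzyloxy)phenyl]chroman-4-yl}-2-[4-(benzyloxy)phenyl]chroman-3-ol | c1ccccc1COc1ccc([C@@H]2C[C@@H](c3c(OCc5ccccc5)cc(OCc5ccccc5)c4c3O[C@H](c3ccc(OCc5ccccc5)cc3)[C@H](O)C4)c3ccc(OCc5ccccc5)cc3O2)cc1 | intermediate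
19 | (2R,3R)-8-[(2S,4R)-7-hydroxy-2-(4-hydroxyphenyl)chroman-4-yl]-2-(4-hydroxyphenyl)chromane-3,5,7-triol | Oc1ccc([C@@H]2C[C@@H](c3c(O)cc(O)c4c3O[C@H](c3ccc(O)cc3)[C@H](O)C4)c3ccc(O)cc3O2)cc1 | target

**Step count and risks**

Total step count: 9. Longest linear sequence: 8 (steps 1–6, 8, 9); step 7 is a one-step side branch.

The three steps most likely to fail:

Step 5 (nitrogen deletion). The hindered amine may be aminated only slowly by the anomeric amide. The isodiazene may also be diverted before the C3–C4 bond closes, through tetrazene formation, tautomerisation to a hydrazone, or disproportionation after cage escape. β-Scission of the O1–C2 bond is a further risk, because it would release a styrene and an ortho-quinone methide whose recombination would erode the C2 configuration. The fallback sets out from 9 and returns at 13, building the N–N bond stepwise by known chemistry. Nitrosation of 9 (tert-butyl nitrite, CH2Cl2) would give the N-nitrosobenzoxazepine F1. Reduction (LiAlH4, THF, 0 °C) would give the N-aminobenzoxazepine F2. Oxidation of this 1,1-disubstituted hydrazine with HgO (or tert-butyl hypochlorite/Et3N) at low temperature would generate isodiazene 11 in the cold, where cage recombination of 12 is favoured, and should give 13.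

Step 6 (C4 oxidation). Hydride abstraction may not stop at the ether: cation 14 may lose a proton to the alkene, which is then oxidised further, or hydride may be taken competitively from C2–H. The fallback sets out from 13 and returns at 18, stopping deliberately at the alkene. One equivalent of DDQ in dioxane without alcohol should dehydrogenate 13 to the (2S)-flav-3-ene F3. Protonation of F3 at C3 with a catalytic strong acid (TfOH or camphorsulfonic acid, CH2Cl2, low temperature) in the presence of excess 17 gives the same cation 14 and should give 18 directly. This acid-catalysed hydroarylation of a flav-3-ene is known chemistry and bypasses 15.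

Step 8 (interflavan bond). Facial selectivity in the capture of cation 14 may be poor (2,4-cis epimer), attack may occur through C6, and the product may be alkylated further. The fallback sets out from 15 and returns at 18, changing the leaving group and the mode of activation. Exchange with benzyl mercaptan (BF3·OEt2, CH2Cl2, −20 °C) would give the 4-benzylthioflavan F4. Thiophilic activation of F4 with AgBF4 in THF at low temperature in the presence of 17 releases cation 14 without a Brønsted or silyl Lewis acid (the classical thioether/silver coupling of flavan units) and should give 18; residual epimers would be separated at that stage.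

**Further compounds**

F1 | step 5 | (2R)-8-(benzyloxy)-2-[4-(benzyloxy)phenyl]-4-nitroso-2,3,4,5-tetrahydro-1,4-benzoxazepine | O1[C@@H](CN(N=O)Cc2ccc(OCc3ccccc3)cc21)c1ccc(OCc3ccccc3)cc1
F2 | step 5 | (2R)-8-(benzyloxy)-2-[4-(benzyloxy)phenyl]-2,3-dihydro-1,4-benzoxazepin-4(5H)-amine | O1[C@@H](CN(N)Cc2ccc(OCc3ccccc3)cc21)c1ccc(OCc3ccccc3)cc1
F3 | step 6 | (2S)-7-(benzyloxy)-2-[4-(benzyloxy)phenyl]-2H-chromene | O1[C@@H](C=Cc2ccc(OCc3ccccc3)cc21)c1ccc(OCc3ccccc3)cc1
F4 | step 8 | (2S,4R)-7-(benzyloxy)-2-[4-(benzyloxy)phenyl]-4-(benzylsulfanyl)-3,4-dihydro-2H-chromene (2,4-trans epimer drawn) | O1[C@@H](C[C@@H](SCc3ccccc3)c2ccc(OCc3ccccc3)cc21)c1ccc(OCc3ccccc3)cc1
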